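**Plan**

- Retrosynthesis: the N1–OMe/C4=O pair goes back to a 4‑methoxypyridine N‑oxide (methyl shift from O4 to the N‑oxide oxygen), C3–OMe to C3–Br, and C8–OMe to a C8 ketone.
- Enabling feature: the hetero ring N1–C2(Me)–C3–C4(O)–C4a–C8a is a pyrrole (N1, C2, C4, C4a, C8a) plus the single carbon C3, lodged between methyl‑bearing C2 and oxygen‑bearing C4. Cutting C2–C3 and C3–C4 removes C3 as a dihalocarbene carbon and leaves a 3‑methoxy‑2‑methylpyrrole fused to a cyclohexanone.
- The pyrrole is cut at both C–N bonds (Paal–Knorr) to a 1,4‑diketone whose ring carbonyl is part of a cyclohexane‑1,2‑dione. The side chain is cut off a 4‑substituted cyclohexenone (Mukaiyama–Michael), and the cyclohexenone is cut to 7‑phenylheptanal and methyl vinyl ketone.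
- Forward order: carbocycle first (Michael addition, aldol condensation), then the pyrrole on its C2–C3 edge, then one‑carbon expansion of the pyrrole to the pyridine, then adjustment to the N‑methoxy‑4‑pyridone.
- Stereochemistry: C5 comes from an enamine‑catalysed Michael addition (catalyst control) and is carried through unchanged. C8 comes from a catalyst‑controlled transfer hydrogenation of the C8 ketone, cis to the C5 chain.

Key step: step 9

Assumption: the diarylprolinol ether is taken to follow its usual face‑shielding model, so the (R)‑catalyst gives the (2S)‑aldehyde (the antipode would be used otherwise), and methoxyacetone is taken to silylate on its methoxy‑bearing side under equilibrating conditions.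

**Route**

Step 1
Reactants: 1 7‑phenylheptan‑1‑ol
Product: 2 7‑phenylheptanal
Conditions: TEMPO (10 mol%), PhI(OAc)2, CH2Cl2, rt
Reagents that add atoms: none
Why: Oxoammonium (TEMPO/PhI(OAc)2) oxidation of an unhindered primary alcohol should stop at the aldehyde and leave the remote phenyl ring untouched.

Step 2
Reactants: 2 7‑phenylheptanal; 3 but‑3‑en‑2‑one (methyl vinyl ketone)
Product: 4 (2S)‑5‑oxo‑2‑(5‑phenylpentyl)hexanal
Conditions: (R)‑2‑[methoxy(diphenyl)methyl]pyrrolidine (5 mol%), ethyl 3,4‑dihydroxybenzoate (20 mol%), neat, 4 °C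
Reagents that add atoms: none
Why: Enamine‑catalysed Michael addition of a linear aldehyde to methyl vinyl ketone, in which the diphenyl(methoxy)methyl group blocks one face of the E‑enamine so that the enone is attacked from the open face, setting C2 (the later C5) under catalyst control.

Step 3
Reactants: 4 (2S)‑5‑oxo‑2‑(5‑phenylpentyl)hexanal
Product: 5 (4S)‑4‑(5‑phenylpentyl)cyclohex‑2‑en‑1‑one
Conditions: aq KOH, nBu4NOH (cat.), Et2O/THF, rt
Reagents that add atoms: none
Why: Intramolecular aldol condensation (ring‑closing half of a Robinson annulation, 6‑(enolexo)‑exo‑trig attack of the methyl‑ketone enolate on the aldehyde, then dehydration); once the ring is closed the stereocentre is the γ‑carbon and brief, mild base should not erode it.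

Step 4
Reactants: 6 1‑methoxypropan‑2‑one (methoxyacetone)
Product: 7 (Z)‑1‑methoxy‑2‑(trimethylsilyloxy)prop‑1‑ene
Conditions: TMSOTf, Et3N, Et2O, 0 °C to rt; distillation
Reagents that add atoms: trimethylsilyl trifluoromethanesulfonate, C[Si](C)(C)OS(=O)(=O)C(F)(F)F
Why: Soft enolisation and O‑silylation under equilibrating amine conditions should favour the more substituted, methoxy‑bearing enol silane, in line with the tendency of α‑alkoxy ketones to enolise toward the alkoxy carbon; the alkene geometry is immaterial.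

Step 5
Reactants: 5 (4S)‑4‑(5‑phenylpentyl)cyclohex‑2‑en‑1‑one; 7 (Z)‑1‑methoxy‑2‑(trimethylsilyloxy)prop‑1‑ene
Product: 8 3‑methoxy‑3‑[(6S)‑6‑(5‑phenylpentyl)‑3‑(trimethylsilyloxy)cyclohex‑2‑en‑1‑yl]propan‑2‑one (side chain trans to the phenylpentyl group; methoxy carbon as an epimer mixture)
Conditions: HNTf2 (2 mol%), CH2Cl2, −78 °C; Et3N quench, non‑aqueous work‑up
Reagents that add atoms: none
Why: Mukaiyama–Michael addition with silyl transfer (Me3SiNTf2 formed in the flask as the Lewis acid): the enol silane attacks C3 of the enone anti to the C4 chain and the ring ketone is returned as a regiodefined C1–C2 enol silane; both new stereocentres are erased when the pyrrole forms.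

Step 6
Reactants: 8 Mukaiyama–Michael enol silane
Product: 10 (4S)‑2‑hydroxy‑3‑(1‑methoxy‑2‑oxopropyl)‑4‑(5‑phenylpentyl)cyclohexan‑1‑one (3,4‑trans; carbinol and methoxy carbons as mixtures), via 2‑silyloxy ketone 9 (not isolated)
Conditions: mCPBA, NaHCO3, CH2Cl2, −20 to 0 °C; then aq citric acid, THF
Reagents that add atoms: 3‑chloroperoxybenzoic acid, OOC(=O)c1cccc(Cl)c1
Why: Rubottom oxidation (epoxidation of the enol silane, 1,4‑silyl shift, mild acidic desilylation) should place the hydroxyl on C2 only, because the enol silane fixes the regiochemistry; the carbinol configuration does not matter.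

Step 7
Reactants: 10 acyloin
Product: 11 (4S)‑3‑(1‑methoxy‑2‑oxopropyl)‑4‑(5‑phenylpentyl)cyclohexane‑1,2‑dione (epimer mixture, partly as its enol)
Conditions: Dess–Martin periodinane, NaHCO3, CH2Cl2, 0 °C to rt; used crude
Reagents that add atoms: none
Why: Dess–Martin oxidation of an acyloin to the 1,2‑dione under near‑neutral conditions, chosen so that the β‑methoxy ketone is not exposed to base that could eliminate methanol.

Step 8
Reactants: 11 triketone
Product: 12 (4S)‑3‑methoxy‑2‑methyl‑4‑(5‑phenylpentyl)‑1,4,5,6‑tetrahydro‑7H‑indol‑7‑one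
Conditions: NH4OAc, AcOH, 50 °C
Reagents that add atoms: ammonium acetate, CC(=O)[O-].[NH4+]
Why: Paal–Knorr pyrrole synthesis in which ammonia bridges the side‑chain ketone and the adjacent ring carbonyl (C2 of the dione), the only carbonyl pair that can close an unstrained five‑membered ring; double dehydration aromatises, C3 and the methoxy carbon become sp2, and the C1 carbonyl is left as the C7 ketone.

Step 9
Reactants: 12 (4S)‑3‑methoxy‑2‑methyl‑4‑(5‑phenylpentyl)‑1,4,5,6‑tetrahydro‑7H‑indol‑7‑one; 13 bromoform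
Product: 15 (5S)‑3‑bromo‑4‑methoxy‑2‑methyl‑5‑(5‑phenylpentyl)‑6,7‑dihydroquinolin‑8(5H)‑one, via dibromocyclopropane 14 (not isolated)
Conditions: CHBr3, 50% aq NaOH, BnEt3NCl (10 mol%), toluene, 0 °C to rt
Reagents that add atoms: none
Why: Hydroxide at the interface deprotonates bromoform and α‑elimination releases CBr2, which adds as an electrophile across the C2=C3 bond of the pyrrole (held in the organic phase largely as its ammonium pyrrolide) to give the 6,6‑dibromo‑2‑azabicyclo[3.1.0]hexene 14; the nitrogen lone pair then opens the internal C2–C3 bond in a disrotatory 2π‑electrocyclic cleavage with loss of bromide, so the carbene carbon becomes the bromine‑bearing C3 of the aromatic pyridine, bonded to the former pyrrole C2 and C3. The closest known reaction type is the Ciamician–Dennstedt rearrangement of pyrroles and indoles to 3‑halopyridines and 3‑haloquinolines under phase‑transfer dihalocarbene generation. The three‑membered ring closes by cheletropic [2+1] addition, and the six‑membered ring arises by expansion of the five‑membered ring through cleavage of the shared bond, not by a cyclisation. No stereocentre is formed, and C4, which is not enolisable, is carried over as C5. The selectivity needed is between the two pyrrole π bonds: the methoxy and methyl groups make C2=C3 the electron‑rich, enol‑ether‑like bond, whereas C3a=C7a is depleted by the conjugated C7 ketone and insertion there would give a meta‑bridged pyridine too strained to form. With every ring carbon substituted no Reimer–Tiemann formylation can occur, and keeping C7 as a ketone avoids the azafulvenium ionisation that an ether at that carbon would invite.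

Step 10
Reactants: 15 bromopyridine ketone
Product: 16 (5S,8R)‑3‑bromo‑4‑methoxy‑2‑methyl‑5‑(5‑phenylpentyl)‑5,6,7,8‑tetrahydroquinolin‑8‑ol
Conditions: RuCl[(R,R)‑TsDPEN](p‑cymene) (1 mol%), HCO2H/Et3N (5:2), CH2Cl2, 30 °C
Reagents that add atoms: none
Why: Noyori asymmetric transfer hydrogenation of an aryl (2‑pyridyl) ketone, in which the (R,R)‑catalyst should deliver hydride to the face that gives the 8R alcohol (by analogy with 1‑tetralone), i.e. hydroxyl cis to the C5 chain, matched with the substrate's own preference for hydride approach anti to the pseudoaxial C5 substituent.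

Step 11
Reactants: 16 bromopyridine alcohol
Product: 17 (5S,8R)‑3‑bromo‑4,8‑dimethoxy‑2‑methyl‑5‑(5‑phenylpentyl)‑5,6,7,8‑tetrahydroquinoline
Conditions: NaH, MeI, THF, 0 °C to rt
Reagents that add atoms: iodomethane, CI
Why: Williamson etherification of the secondary alkoxide without breaking the C8–O bond, so the configuration is kept; the pyridine nitrogen, flanked by the C2 methyl and C8 and deactivated by bromine, should quaternise only slowly.

Step 12
Reactants: 17 bromopyridine methyl ether
Product: 18 (5S,8R)‑3,4,8‑trimethoxy‑2‑methyl‑5‑(5‑phenylpentyl)‑5,6,7,8‑tetrahydroquinoline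
Conditions: CuI (20 mol%), NaOMe, MeOH/DMF, 110 °C
Reagents that add atoms: sodium methoxide, C[O-].[Na+]
Why: Ullmann‑type copper‑catalysed methoxylation of an aryl bromide, routinely run next to an ortho oxygen substituent; any methoxide exchange at C4 is degenerate and no ketone remains to condense.

Step 13
Reactants: 18 trimethoxypyridine
Product: 19 (5S,8R)‑3,4,8‑trimethoxy‑2‑methyl‑5‑(5‑phenylpentyl)‑5,6,7,8‑tetrahydroquinoline 1‑oxide
Conditions: mCPBA, CH2Cl2, 0 °C to rt
Reagents that add atoms: 3‑chloroperoxybenzoic acid, OOC(=O)c1cccc(Cl)c1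
Why: Peracid N‑oxidation of an electron‑rich 2,6‑dialkylpyridine, with no alkene or amine to compete and with ethers and the phenyl ring inert.

Step 14
Reactants: 19 N‑oxide
Product: 21 Waltherione H, (5S,8R)‑1,3,8‑trimethoxy‑2‑methyl‑5‑(5‑phenylpentyl)‑5,6,7,8‑tetrahydroquinolin‑4(1H)‑one, via tetramethoxyquinolinium iodide 20 (not isolated)
Conditions: MeI (excess), MeCN, 70 °C, sealed tube
Reagents that add atoms: iodomethane, CI
Why: Alkyl‑halide‑mediated isomerisation of a 4‑alkoxypyridine N‑oxide to a 1‑alkoxy‑4‑pyridone: the N‑oxide oxygen is methylated, then iodide removes by SN2 the O4 methyl group, the only methoxy group conjugated with the pyridinium nitrogen, so the 3‑ and 8‑methoxy groups should stay.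

**Compound list**

1 | 7‑phenylheptan‑1‑ol | OCCCCCCCc1ccccc1 | starting material
2 | 7‑phenylheptanal | O=CCCCCCCc1ccccc1 | intermediate
3 | but‑3‑en‑2‑one | C=CC(C)=O | starting material
4 | (2S)‑5‑oxo‑2‑(5‑phenylpentyl)hexanal | O=C[C@@H](CCCCCc1ccccc1)CCC(C)=O | intermediate
5 | (4S)‑4‑(5‑phenylpentyl)cyclohex‑2‑en‑1‑one | O=C1C=C[C@@H](CCCCCc2ccccc2)CC1 | intermediate
6 | 1‑methoxypropan‑2‑one | COCC(C)=O | starting material
7 | (Z)‑1‑methoxy‑2‑(trimethylsilyloxy)prop‑1‑ene | CO/C=C(/C)O[Si](C)(C)C | intermediate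
8 | 3‑methoxy‑3‑[(6S)‑6‑(5‑phenylpentyl)‑3‑(trimethylsilyloxy)cyclohex‑2‑en‑1‑yl]propan‑2‑one (1,6‑trans) | CC(=O)C(OC)[C@H]1C=C(O[Si](C)(C)C)CC[C@@H]1CCCCCc1ccccc1 | intermediate
9 | (4S)‑3‑(1‑methoxy‑2‑oxopropyl)‑4‑(5‑phenylpentyl)‑2‑(trimethylsilyloxy)cyclohexan‑1‑one | CC(=O)C(OC)[C@H]1C(O[Si](C)(C)C)C(=O)CC[C@@H]1CCCCCc1ccccc1 | intermediate (not isolated)
10 | (4S)‑2‑hydroxy‑3‑(1‑methoxy‑2‑oxopropyl)‑4‑(5‑phenylpentyl)cyclohexan‑1‑one | CC(=O)C(OC)[C@H]1C(O)C(=O)CC[C@@H]1CCCCCc1ccccc1 | intermediate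
11 | (4S)‑3‑(1‑methoxy‑2‑oxopropyl)‑4‑(5‑phenylpentyl)cyclohexane‑1,2‑dione | CC(=O)C(OC)C1C(=O)C(=O)CC[C@@H]1CCCCCc1ccccc1 | intermediate
12 | (4S)‑3‑methoxy‑2‑methyl‑4‑(5‑phenylpentyl)‑1,4,5,6‑tetrahydro‑7H‑indol‑7‑one | COc1c(C)[nH]c2c1[C@@H](CCCCCc1ccccc1)CCC2=O | intermediate
13 | bromoform | BrC(Br)Br | starting material
14 | dibromocyclopropane adduct of 12 across C2–C3 (6,6‑dibromo‑2‑azabicyclo[3.1.0]hex‑3‑ene core) | COC12C(Br)(Br)C1(C)NC1=C2[C@@H](CCCCCc2ccccc2)CCC1=O | intermediate (not isolated)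
15 | (5S)‑3‑bromo‑4‑methoxy‑2‑methyl‑5‑(5‑phenylpentyl)‑6,7‑dihydroquinolin‑8(5H)‑one | Cc1nc2c(c(OC)c1Br)[C@@H](CCCCCc1ccccc1)CCC2=O | intermediate
16 | (5S,8R)‑3‑bromo‑4‑methoxy‑2‑methyl‑5‑(5‑phenylpentyl)‑5,6,7,8‑tetrahydroquinolin‑8‑ol | Cc1nc2c(c(OC)c1Br)[C@@H](CCCCCc1ccccc1)CC[C@H]2O | intermediate
17 | (5S,8R)‑3‑bromo‑4,8‑dimethoxy‑2‑methyl‑5‑(5‑phenylpentyl)‑5,6,7,8‑tetrahydroquinoline | Cc1nc2c(c(OC)c1Br)[C@@H](CCCCCc1ccccc1)CC[C@H]2OC | intermediate
18 | (5S,8R)‑3,4,8‑trimethoxy‑2‑methyl‑5‑(5‑phenylpentyl)‑5,6,7,8‑tetrahydroquinoline | COc1c(C)nc2c(c1OC)[C@@H](CCCCCc1ccccc1)CC[C@H]2OC | intermediate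
19 | (5S,8R)‑3,4,8‑trimethoxy‑2‑methyl‑5‑(5‑phenylpentyl)‑5,6,7,8‑tetrahydroquinoline 1‑oxide | COc1c(C)[n+]([O-])c2c(c1OC)[C@@H](CCCCCc1ccccc1)CC[C@H]2OC | intermediate
20 | (5S,8R)‑1,3,4,8‑tetramethoxy‑2‑methyl‑5‑(5‑phenylpentyl)‑5,6,7,8‑tetrahydroquinolin‑1‑ium iodide | COc1c(C)[n+](OC)c2c(c1OC)[C@@H](CCCCCc1ccccc1)CC[C@H]2OC.[I-] | intermediate (not isolated)
21 | Waltherione H, (5S,8R)‑1,3,8‑trimethoxy‑2‑methyl‑5‑(5‑phenylpentyl)‑5,6,7,8‑tetrahydroquinolin‑4(1H)‑one | COc1c(C)n(OC)c2c(c1=O)[C@@H](CCCCCc1ccccc1)CC[C@H]2OC | target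

**Step count and risks**

Total steps: 14. Longest linear sequence: 13 steps (1 to 21 through steps 1–3 and 5–14; step 4 prepares the side reagent 7).

Steps most likely to fail:

1. Step 9. The pyrrolide may be diverted into carbon‑dibromomethylation followed by protonation (non‑aromatisable 2H‑ or 3H‑pyrroles), into attack at nitrogen and N‑formylation, or into base‑mediated condensation of the ketone, instead of cyclopropanation and ring opening. The fallback sets out from 12 and returns at 18. The insertion is moved to base‑free conditions on the neutral pyrrole and to the chloro series: 12 is heated with Cl3CCO2Na in DME (thermal decarboxylation to dichlorocarbene), giving through the dichlorocyclopropane F1 the 3‑chloropyridine ketone F2. F2 is taken through the same transfer hydrogenation to the chloro alcohol F3 and the same O‑methylation to the chloro methyl ether F4. The C3–Cl bond of F4 is then methoxylated under palladium catalysis (Pd2(dba)3, tBuBrettPhos, NaOtBu, MeOH, 1,4‑dioxane, 80 °C) to give 18.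

2. Step 5. Conjugate addition to the γ‑branched enone may be slow, with desilylation or 1,2‑addition taking over, or the regioisomeric enol silane may be carried through and build the wrong connectivity. The fallback sets out from 5 and returns at 8, using a donor that can enolise in one direction only and is more nucleophilic. Methoxyacetyl chloride and ethanethiol give S‑ethyl 2‑methoxyethanethioate F5, and LiN(iPr)2/TMSCl converts it into the silyl ketene S,O‑acetal F6. Mukaiyama–Michael addition of F6 to 5 under the same catalysis gives the thioester enol silane F7. Fukuyama coupling of F7 (MeZnI, PdCl2(PPh3)2, toluene, rt) turns the thioester into the methyl ketone without touching the ring enol silane, which is 8.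

3. Step 14. The methyl transfer may stall at the N‑oxide/alkoxypyridinium equilibrium, or demethylation may stray to the 3‑methoxy group. The fallback sets out from 18 and returns at 21 by a stepwise deprotect‑and‑methylate sequence. Selective nucleophilic cleavage of the 4‑methoxy group of 18 with LiBH(s‑Bu)3 in THF gives the NH‑4‑pyridone F8, and O‑acylation with ClCO2Et/Et3N gives the 4‑pyridyl ethyl carbonate F9. mCPBA converts F9 into its N‑oxide F10, and aq KOH/EtOH removes the carbonate to give the 1‑hydroxy‑4‑pyridone F11. Methylation of the N–OH group of F11 with MeI/K2CO3 in DMF gives 21.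

**Further compounds**

F1 | step 9 | dichlorocyclopropane adduct of 12 across C2–C3 | COC12C(Cl)(Cl)C1(C)NC1=C2[C@@H](CCCCCc2ccccc2)CCC1=O
F2 | step 9 | (5S)‑3‑chloro‑4‑methoxy‑2‑methyl‑5‑(5‑phenylpentyl)‑6,7‑dihydroquinolin‑8(5H)‑one | Cc1nc2c(c(OC)c1Cl)[C@@H](CCCCCc1ccccc1)CCC2=O
F3 | step 9 | (5S,8R)‑3‑chloro‑4‑methoxy‑2‑methyl‑5‑(5‑phenylpentyl)‑5,6,7,8‑tetrahydroquinolin‑8‑ol | Cc1nc2c(c(OC)c1Cl)[C@@H](CCCCCc1ccccc1)CC[C@H]2O
F4 | step 9 | (5S,8R)‑3‑chloro‑4,8‑dimethoxy‑2‑methyl‑5‑(5‑phenylpentyl)‑5,6,7,8‑tetrahydroquinoline | Cc1nc2c(c(OC)c1Cl)[C@@H](CCCCCc1ccccc1)CC[C@H]2OC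
F5 | step 5 | S‑ethyl 2‑methoxyethanethioate | COCC(=O)SCC
F6 | step 5 | {[1‑(ethylsulfanyl)‑2‑methoxyethenyl]oxy}(trimethyl)silane | COC=C(O[Si](C)(C)C)SCC
F7 | step 5 | S‑ethyl 2‑methoxy‑2‑[(6S)‑6‑(5‑phenylpentyl)‑3‑(trimethylsilyloxy)cyclohex‑2‑en‑1‑yl]ethanethioate (1,6‑trans) | CCSC(=O)C(OC)[C@H]1C=C(O[Si](C)(C)C)CC[C@@H]1CCCCCc1ccccc1
F8 | step 14 | (5S,8R)‑3,8‑dimethoxy‑2‑methyl‑5‑(5‑phenylpentyl)‑5,6,7,8‑tetrahydroquinolin‑4(1H)‑one | COc1c(C)[nH]c2c(c1=O)[C@@H](CCCCCc1ccccc1)CC[C@H]2OC
F9 | step 14 | ethyl (5S,8R)‑3,8‑dimethoxy‑2‑methyl‑5‑(5‑phenylpentyl)‑5,6,7,8‑tetrahydroquinolin‑4‑yl carbonate | CCOC(=O)Oc1c(OC)c(C)nc2c1[C@@H](CCCCCc1ccccc1)CC[C@H]2OC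
F10 | step 14 | ethyl (5S,8R)‑3,8‑dimethoxy‑2‑methyl‑1‑oxido‑5‑(5‑phenylpentyl)‑5,6,7,8‑tetrahydroquinolin‑1‑ium‑4‑yl carbonate | CCOC(=O)Oc1c(OC)c(C)[n+]([O-])c2c1[C@@H](CCCCCc1ccccc1)CC[C@H]2OC
F11 | step 14 | (5S,8R)‑1‑hydroxy‑3,8‑dimethoxy‑2‑methyl‑5‑(5‑phenylpentyl)‑5,6,7,8‑tetrahydroquinolin‑4(1H)‑one | COc1c(C)n(O)c2c(c1=O)[C@@H](CCCCCc1ccccc1)CC[C@H]2OC
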